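## Retrosynthetic overview

1. The target comes from ovatodiolide by a final singlet-oxygen ene reaction, which turns the C4(CH3)=C5 alkene into the C4 exo-methylene / C5–OOH unit.
2. The butenolide (third ring, which also defines the 14-membered carbocycle) comes from transannular ring-closing metathesis (C8=C9) of a 15-membered macrolactone. That macrolactone (second ring) is closed at O–C19 from a C10-hydroxy acrylic acid.
3. The α-methylene-γ-butyrolactone (first ring) comes from the key intermolecular allylboration/lactonisation (C1–C14 bond) of a C9–C14 enal with a 2-(methoxycarbonyl)allylboronate carrying C1–C8. This step sets C1 and C14.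
4. The enal comes from (R)-epichlorohydrin (C10) and ethynyltrimethylsilane; zirconium-catalysed carboalumination fixes the E-C12=C13 bond.
5. The boronate comes from 2-methylidenepropane-1,3-diol by two Johnson–Claisen rearrangements (E-C4=C5), alkyne homologation to a ynoate, and syn-hydroalumination/borylmethylation.

Atom numbers are cembrane numbers: C1 (lactone CH), C2–C3, C4 (bears C18), C5, C6–C7, C8 (butenolide α-carbon; C19 is its C=O), C9, C10 (butenolide O–CH), C11, C12 (bears CH3), C13, C14 (lactone O–CH), C15 (=C17H2), C16 (lactone C=O). The target SMILES corresponds to 1R,5R,10R,14S, 12E, with a trans-fused α-methylene lactone.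

Assumption: singlet oxygen attacks the exposed face of C4=C5 of ovatodiolide, as in the presumed natural formation of the 5β-hydroperoxide; the 5-epimer and the tertiary C4 hydroperoxide, if formed, are removed by chromatography.

## Route

Step 1
Reactants: 1 (R)-epichlorohydrin; 2 ethynyltrimethylsilane
Product: 4 (2R)-1-chloro-5-(trimethylsilyl)pent-4-yn-2-ol, via lithium acetylide 3 (not isolated)
Conditions: 2, n-BuLi, THF, −78 °C; BF3·OEt2; then 1, −78 °C; H2O
Reagents that add atoms: none
Why: Yamaguchi–Hirao alkynylation; the BF3-activated epoxide is opened by the acetylide at its unsubstituted CH2 (SN2), so the carbinol centre (future C10) is carried over unchanged as 2R.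

Step 2
Reactants: 4 (2R)-1-chloro-5-(trimethylsilyl)pent-4-yn-2-ol
Product: 6 (3R)-6-(trimethylsilyl)hex-1-en-5-yn-3-ol, via epoxide 5 (not isolated)
Conditions: Me3SI (4 equiv), n-BuLi (3.9 equiv), THF, −20 °C → rt; H2O
Reagents that add atoms: trimethylsulfonium iodide, C[S+](C)C.[I-]
Why: Base closes the chlorohydrin to the terminal epoxide, and excess dimethylsulfonium methylide opens it at CH2 and eliminates Me2S (ylide one-carbon homologation of an epoxide to an allylic alcohol), without touching the stereocentre.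

Step 3
Reactants: 6 (3R)-6-(trimethylsilyl)hex-1-en-5-yn-3-ol
Product: 7 (3R)-3-[(tert-butyldimethylsilyl)oxy]-6-(trimethylsilyl)hex-1-en-5-yne
Conditions: TBSCl, imidazole, DMF, rt
Reagents that add atoms: tert-butyldimethylsilyl chloride, CC(C)(C)[Si](C)(C)Cl
Why: Standard imidazole-mediated silylation protects the secondary alcohol against AlMe3 and the later allylboration.

Step 4
Reactants: 7 (3R)-3-[(tert-butyldimethylsilyl)oxy]-6-(trimethylsilyl)hex-1-en-5-yne
Product: 8 (3R)-3-[(tert-butyldimethylsilyl)oxy]hex-1-en-5-yne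
Conditions: K2CO3 (0.2 equiv), MeOH, rt
Reagents that add atoms: none
Why: Methanolysis cleaves the C(sp)–Si bond selectively over the silyl ether and frees the terminal alkyne for carbometalation.

Step 5
Reactants: 8 (3R)-3-[(tert-butyldimethylsilyl)oxy]hex-1-en-5-yne
Product: 11 (2E,5R)-5-[(tert-butyldimethylsilyl)oxy]-3-methylhepta-2,6-dien-1-ol, via alkenylalane 9 (not isolated), via lithium alanate 10 (not isolated)
Conditions: AlMe3 (2.5 equiv), Cp2ZrCl2 (0.25 equiv), CH2Cl2, 0 °C → rt; evaporate; n-BuLi, THF, −30 °C; (CH2O)n, rt; aq. KNaC4H4O6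
Reagents that add atoms: trimethylaluminium, C[Al](C)C; paraformaldehyde (as CH2O), C=O
Why: Negishi zirconium-catalysed carboalumination adds CH3 and Al syn across the terminal alkyne with Al at the terminus, and the derived alanate attacks formaldehyde with retention, which fixes the 12E trisubstituted alkene.

Step 6
Reactants: 11 (2E,5R)-5-[(tert-butyldimethylsilyl)oxy]-3-methylhepta-2,6-dien-1-ol
Product: 12 (2E,5R)-5-[(tert-butyldimethylsilyl)oxy]-3-methylhepta-2,6-dienal
Conditions: MnO2 (15 equiv), CH2Cl2, rt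
Reagents that add atoms: none
Why: MnO2 oxidises only the allylic alcohol to the enal, without E/Z isomerisation or loss of the silyl ether.

Step 7
Reactants: 13 2-methylidenepropane-1,3-diol
Product: 15 2-{[(tert-butyldimethylsilyl)oxy]methyl}prop-2-en-1-ol, via sodium alkoxide 14 (not isolated)
Conditions: NaH (1.0 equiv), THF, 0 °C → rt; TBSCl (1.0 equiv)
Reagents that add atoms: tert-butyldimethylsilyl chloride, CC(C)(C)[Si](C)(C)Cl
Why: The monosodium alkoxide of the symmetrical diol precipitates and is silylated once (McDougal monoprotection), differentiating the two CH2OH arms.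

Step 8
Reactants: 15 2-{[(tert-butyldimethylsilyl)oxy]methyl}prop-2-en-1-ol; 16 triethyl orthoacetate
Product: 18 ethyl 4-{[(tert-butyldimethylsilyl)oxy]methyl}pent-4-enoate, via ketene acetal 17 (not isolated)
Conditions: EtCO2H (5 mol%), 140 °C, EtOH distilled off
Reagents that add atoms: none
Why: Johnson–Claisen rearrangement; the [3,3]-shift of the ketene acetal attaches the acetate unit to the former =CH2 terminus and regenerates the 1,1-disubstituted alkene (future C8=CH2).

Step 9
Reactants: 18 ethyl 4-{[(tert-butyldimethylsilyl)oxy]methyl}pent-4-enoate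
Product: 19 4-{[(tert-butyldimethylsilyl)oxy]methyl}pent-4-enal
Conditions: i-Bu2AlH (1.05 equiv), CH2Cl2, −78 °C; MeOH; aq. KNaC4H4O6
Reagents that add atoms: none
Why: Partial ester reduction; at −78 °C the tetrahedral aluminium hemiacetal is stable and releases the aldehyde (C5) only on work-up.

Step 10
Reactants: 19 4-{[(tert-butyldimethylsilyl)oxy]methyl}pent-4-enal; 20 isopropenylmagnesium bromide
Product: 21 rac-6-{[(tert-butyldimethylsilyl)oxy]methyl}-2-methylhepta-1,6-dien-3-ol
Conditions: THF, −78 → 0 °C; H2O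
Reagents that add atoms: none
Why: Grignard 1,2-addition gives the isopropenyl carbinol; its configuration is irrelevant because this carbon becomes sp2 in the next step.

Step 11
Reactants: 21 rac-6-{[(tert-butyldimethylsilyl)oxy]methyl}-2-methylhepta-1,6-dien-3-ol; 16 triethyl orthoacetate
Product: 23 ethyl (4E)-8-{[(tert-butyldimethylsilyl)oxy]methyl}-4-methylnona-4,8-dienoate, via ketene acetal 22 (not isolated)
Conditions: EtCO2H (5 mol%), 140 °C, EtOH distilled off
Reagents that add atoms: none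
Why: Second Johnson–Claisen rearrangement; the chair transition state with the carbinol substituent equatorial gives the 4E trisubstituted alkene (typically ≥95:5) and adds C1–C2.

Step 12
Reactants: 23 ethyl (4E)-8-{[(tert-butyldimethylsilyl)oxy]methyl}-4-methylnona-4,8-dienoate
Product: 24 (4E)-8-{[(tert-butyldimethylsilyl)oxy]methyl}-4-methylnona-4,8-dienal
Conditions: i-Bu2AlH (1.05 equiv), CH2Cl2, −78 °C; MeOH; aq. KNaC4H4O6
Reagents that add atoms: none
Why: Partial ester reduction as in step 9 gives the C1 aldehyde without affecting the alkenes or the silyl ether.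

Step 13
Reactants: 24 (4E)-8-{[(tert-butyldimethylsilyl)oxy]methyl}-4-methylnona-4,8-dienal
Product: 25 tert-butyldimethyl{[(5E)-6-methyl-2-methylidenedec-5-en-9-yn-1-yl]oxy}silane
Conditions: dimethyl (1-diazo-2-oxopropyl)phosphonate, K2CO3 (2 equiv), MeOH, 0 °C → rt
Reagents that add atoms: dimethyl (1-diazo-2-oxopropyl)phosphonate, COP(=O)(OC)C(=[N+]=[N-])C(C)=O
Why: Ohira–Bestmann (Seyferth–Gilbert) homologation converts the aldehyde into the terminal alkyne (adds C15) under mild carbonate conditions.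

Step 14
Reactants: 25 tert-butyldimethyl{[(5E)-6-methyl-2-methylidenedec-5-en-9-yn-1-yl]oxy}silane
Product: 27 methyl (6E)-10-{[(tert-butyldimethylsilyl)oxy]methyl}-6-methylundeca-6,10-dien-2-ynoate, via lithium acetylide 26 (not isolated)
Conditions: n-BuLi, THF, −78 °C; ClCO2Me, −78 → 0 °C
Reagents that add atoms: methyl chloroformate, COC(=O)Cl
Why: Deprotonation of the terminal alkyne and C-acylation by the chloroformate gives the ynoate (adds C16).

Step 15
Reactants: 27 methyl (6E)-10-{[(tert-butyldimethylsilyl)oxy]methyl}-6-methylundeca-6,10-dien-2-ynoate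
Product: 29 methyl (2Z,6E)-10-{[(tert-butyldimethylsilyl)oxy]methyl}-6-methyl-2-[(4,4,5,5-tetramethyl-1,3,2-dioxaborolan-2-yl)methyl]undeca-2,6,10-trienoate, via vinylalane 28 (not isolated)
Conditions: i-Bu2AlH (1.3 equiv), HMPA (2.6 equiv), THF, 0 °C; ICH2Bpin (1.5 equiv), 0 °C → rt
Reagents that add atoms: 2-(iodomethyl)-4,4,5,5-tetramethyl-1,3,2-dioxaborolane, ICB1OC(C)(C)C(C)(C)O1
Why: Conjugate syn-hydroalumination of the ynoate puts Al on the α-carbon cis to the new β-H, and C-alkylation by the iodomethylboronate with retention leaves the C2 chain cis to CO2CH3 and trans to CH2B, the E-crotyl-type geometry needed for an anti allylboration.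

Step 16
Reactants: 12 (2E,5R)-5-[(tert-butyldimethylsilyl)oxy]-3-methylhepta-2,6-dienal; 29 allylboronate (1.2 equiv)
Product: 31 (4R,5S)-5-[(1E,4R)-4-[(tert-butyldimethylsilyl)oxy]-2-methylhexa-1,5-dien-1-yl]-4-[(3E)-7-{[(tert-butyldimethylsilyl)oxy]methyl}-3-methylocta-3,7-dien-1-yl]-3-methylideneoxolan-2-one, via borate ester 30 (not isolated)
Conditions: (R)-TRIP [(R)-3,3′-bis(2,4,6-triisopropylphenyl)-1,1′-binaphthyl-2,2′-diyl hydrogen phosphate] (10 mol%), PhMe, 4 Å MS, rt, 48 h; then PPTS (0.2 equiv), 40 °C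
Reagents that add atoms: none
Why: Carbonyl allylboration through a closed chair transition state puts the γ-substituent equatorial and gives the anti borate, hence the trans lactone after lactonisation; the chiral phosphoric acid, by analogy with its allyl- and crotyl-Bpin additions, directs attack to the Re face of the aldehyde (14S, 1R), and any wrong-face product is a separable diastereomer because C10 is fixed.

Step 17
Reactants: 31 bis-silyl lactone
Product: 32 (4R,5S)-5-[(1E,4R)-4-hydroxy-2-methylhexa-1,5-dien-1-yl]-4-[(3E)-7-(hydroxymethyl)-3-methylocta-3,7-dien-1-yl]-3-methylideneoxolan-2-one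
Conditions: HF·pyridine, pyridine, THF, 0 °C → rt
Reagents that add atoms: none
Why: Buffered fluoride cleaves both silyl ethers while leaving the Michael-acceptor lactone and the allylic C–O bonds intact.

Step 18
Reactants: 32 diol
Product: 33 (5E)-8-[(2S,3R)-2-[(1E,4R)-4-hydroxy-2-methylhexa-1,5-dien-1-yl]-4-methylidene-5-oxooxolan-3-yl]-6-methyl-2-methylideneoct-5-enal
Conditions: TEMPO (0.2 equiv), PhI(OAc)2 (1.2 equiv), CH2Cl2, 0 °C → rt
Reagents that add atoms: none
Why: Oxoammonium (TEMPO) oxidation is selective for the primary allylic alcohol over the secondary C10–OH and stops at the enal.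

Step 19
Reactants: 33 hydroxy enal
Product: 34 (5E)-8-[(2S,3R)-2-[(1E,4R)-4-hydroxy-2-methylhexa-1,5-dien-1-yl]-4-methylidene-5-oxooxolan-3-yl]-6-methyl-2-methylideneoct-5-enoic acid
Conditions: NaClO2, NaH2PO4, 2-methyl-2-butene (20 equiv), t-BuOH/H2O, 0 °C → rt
Reagents that add atoms: sodium chlorite, [Na+].[O-]Cl=O
Why: Pinnick oxidation converts the enal into the 2-substituted acrylic acid, with 2-methyl-2-butene scavenging HOCl so that the alkenes and the free C10–OH are untouched.

Step 20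
Reactants: 34 hydroxy acid
Product: 36 15-membered macrolactone (O–C19 bond; 1R,10R,14S), via mixed anhydride 35 (not isolated)
Conditions: MNBA (2-methyl-6-nitrobenzoic anhydride, 1.4 equiv), DMAP (6 equiv), CH2Cl2, rt, slow addition of 34 over 12 h, final 1 mM
Reagents that add atoms: none
Why: Shiina macrolactonisation; the mixed anhydride is activated by DMAP and captured by the C10 hydroxyl under high dilution, closing the 15-membered ring by acyl–O bond formation with retention at C10.

Step 21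
Reactants: 36 macrolactone
Product: 37 ovatodiolide
Conditions: second-generation Grubbs catalyst RuCl2(=CHPh)(PCy3)(H2IMes) (15 mol%), PhMe, 80 °C, 1 mM
Reagents that add atoms: none
Why: Transannular ring-closing metathesis; the ruthenium alkylidene forms at the monosubstituted C10 vinyl group and closes onto the adjacent acrylate CH2= to give the butenolide with loss of ethene, a closure used before for cembranolide butenolides, while the hindered α-methylene lactone and trisubstituted alkenes do not engage.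

Step 22
Reactants: 37 ovatodiolide
Product: 38 4-methylene-5β-hydroperoxyovatodiolide
Conditions: O2, tetraphenylporphyrin (1 mol%), visible light, CH2Cl2, −20 °C
Reagents that add atoms: dioxygen, O=O
Why: Schenck ene reaction; singlet oxygen reacts only with the electron-rich isolated C4=C5 bond (C12=C13 is deactivated by its allylic acyloxy groups, the other two alkenes are conjugated), abstracts a C18 hydrogen on the more crowded side (cis effect) and bonds to C5 from the exposed face, giving the 5R hydroperoxide and the 4(18) exo-methylene.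

## Compound list

1 | (R)-epichlorohydrin, (2R)-2-(chloromethyl)oxirane | ClC[C@H]1CO1 | starting material
2 | ethynyltrimethylsilane | C#C[Si](C)(C)C | starting material
3 | lithium (trimethylsilyl)acetylide | [Li]C#C[Si](C)(C)C | intermediate
4 | (2R)-1-chloro-5-(trimethylsilyl)pent-4-yn-2-ol | ClC[C@H](O)CC#C[Si](C)(C)C | intermediate
5 | (2R)-2-[3-(trimethylsilyl)prop-2-yn-1-yl]oxirane | C1[C@H](O1)CC#C[Si](C)(C)C | intermediate
6 | (3R)-6-(trimethylsilyl)hex-1-en-5-yn-3-ol | C=C[C@H](O)CC#C[Si](C)(C)C | intermediate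
7 | (3R)-3-[(tert-butyldimethylsilyl)oxy]-6-(trimethylsilyl)hex-1-en-5-yne | C=C[C@H](O[Si](C)(C)C(C)(C)C)CC#C[Si](C)(C)C | intermediate
8 | (3R)-3-[(tert-butyldimethylsilyl)oxy]hex-1-en-5-yne | C=C[C@H](O[Si](C)(C)C(C)(C)C)CC#C | intermediate
9 | [(1E,4R)-4-[(tert-butyldimethylsilyl)oxy]-2-methylhexa-1,5-dien-1-yl]dimethylalumane | C[Al](C)/C=C(\C)C[C@@H](O[Si](C)(C)C(C)(C)C)C=C | intermediate
10 | lithium butyl[(1E,4R)-4-[(tert-butyldimethylsilyl)oxy]-2-methylhexa-1,5-dien-1-yl]dimethylaluminate | [Li+].CCCC[Al-](C)(C)/C=C(\C)C[C@@H](O[Si](C)(C)C(C)(C)C)C=C | intermediate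
11 | (2E,5R)-5-[(tert-butyldimethylsilyl)oxy]-3-methylhepta-2,6-dien-1-ol | OC/C=C(\C)C[C@@H](O[Si](C)(C)C(C)(C)C)C=C | intermediate
12 | (2E,5R)-5-[(tert-butyldimethylsilyl)oxy]-3-methylhepta-2,6-dienal | O=C/C=C(\C)C[C@@H](O[Si](C)(C)C(C)(C)C)C=C | intermediate
13 | 2-methylidenepropane-1,3-diol | C=C(CO)CO | starting material
14 | sodium 2-(hydroxymethyl)prop-2-en-1-olate | [Na+].[O-]CC(=C)CO | intermediate
15 | 2-{[(tert-butyldimethylsilyl)oxy]methyl}prop-2-en-1-ol | C=C(CO)CO[Si](C)(C)C(C)(C)C | intermediate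
16 | triethyl orthoacetate (1,1,1-triethoxyethane) | CC(OCC)(OCC)OCC | starting material
17 | tert-butyl[(2-{[(1-ethoxyethenyl)oxy]methyl}prop-2-en-1-yl)oxy]dimethylsilane | C=C(OCC)OCC(=C)CO[Si](C)(C)C(C)(C)C | intermediate
18 | ethyl 4-{[(tert-butyldimethylsilyl)oxy]methyl}pent-4-enoate | CCOC(=O)CCC(=C)CO[Si](C)(C)C(C)(C)C | intermediate
19 | 4-{[(tert-butyldimethylsilyl)oxy]methyl}pent-4-enal | O=CCCC(=C)CO[Si](C)(C)C(C)(C)C | intermediate
20 | isopropenylmagnesium bromide | CC(=C)[Mg]Br | starting material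
21 | rac-6-{[(tert-butyldimethylsilyl)oxy]methyl}-2-methylhepta-1,6-dien-3-ol | CC(=C)C(O)CCC(=C)CO[Si](C)(C)C(C)(C)C | intermediate
22 | rac-tert-butyl({5-[(1-ethoxyethenyl)oxy]-6-methyl-2-methylidenehept-6-en-1-yl}oxy)dimethylsilane | C=C(OCC)OC(CCC(=C)CO[Si](C)(C)C(C)(C)C)C(C)=C | intermediate
23 | ethyl (4E)-8-{[(tert-butyldimethylsilyl)oxy]methyl}-4-methylnona-4,8-dienoate | CCOC(=O)CC/C(C)=C/CCC(=C)CO[Si](C)(C)C(C)(C)C | intermediate
24 | (4E)-8-{[(tert-butyldimethylsilyl)oxy]methyl}-4-methylnona-4,8-dienal | O=CCC/C(C)=C/CCC(=C)CO[Si](C)(C)C(C)(C)C | intermediate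
25 | tert-butyldimethyl{[(5E)-6-methyl-2-methylidenedec-5-en-9-yn-1-yl]oxy}silane | C#CCC/C(C)=C/CCC(=C)CO[Si](C)(C)C(C)(C)C | intermediate
26 | lithium acetylide of 25 | [Li]C#CCC/C(C)=C/CCC(=C)CO[Si](C)(C)C(C)(C)C | intermediate
27 | methyl (6E)-10-{[(tert-butyldimethylsilyl)oxy]methyl}-6-methylundeca-6,10-dien-2-ynoate | COC(=O)C#CCC/C(C)=C/CCC(=C)CO[Si](C)(C)C(C)(C)C | intermediate
28 | methyl (2E,6E)-2-(diisobutylalumanyl)-10-{[(tert-butyldimethylsilyl)oxy]methyl}-6-methylundeca-2,6,10-trienoate | COC(=O)/C([Al](CC(C)C)CC(C)C)=C\CC/C(C)=C/CCC(=C)CO[Si](C)(C)C(C)(C)C | intermediate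
29 | methyl (2Z,6E)-10-{[(tert-butyldimethylsilyl)oxy]methyl}-6-methyl-2-[(4,4,5,5-tetramethyl-1,3,2-dioxaborolan-2-yl)methyl]undeca-2,6,10-trienoate | COC(=O)/C(CB1OC(C)(C)C(C)(C)O1)=C\CC/C(C)=C/CCC(=C)CO[Si](C)(C)C(C)(C)C | intermediate
30 | methyl (3R,4S,5E,8R)-8-[(tert-butyldimethylsilyl)oxy]-3-[(3E)-7-{[(tert-butyldimethylsilyl)oxy]methyl}-3-methylocta-3,7-dien-1-yl]-6-methyl-2-methylidene-4-[(4,4,5,5-tetramethyl-1,3,2-dioxaborolan-2-yl)oxy]deca-5,9-dienoate | COC(=O)C(=C)[C@@H](CC/C(C)=C/CCC(=C)CO[Si](C)(C)C(C)(C)C)[C@@H](OB1OC(C)(C)C(C)(C)O1)/C=C(\C)C[C@@H](O[Si](C)(C)C(C)(C)C)C=C | intermediate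
31 | (4R,5S)-5-[(1E,4R)-4-[(tert-butyldimethylsilyl)oxy]-2-methylhexa-1,5-dien-1-yl]-4-[(3E)-7-{[(tert-butyldimethylsilyl)oxy]methyl}-3-methylocta-3,7-dien-1-yl]-3-methylideneoxolan-2-one | C=C1C(=O)O[C@@H](/C=C(\C)C[C@@H](O[Si](C)(C)C(C)(C)C)C=C)[C@@H]1CC/C(C)=C/CCC(=C)CO[Si](C)(C)C(C)(C)C | intermediate
32 | (4R,5S)-5-[(1E,4R)-4-hydroxy-2-methylhexa-1,5-dien-1-yl]-4-[(3E)-7-(hydroxymethyl)-3-methylocta-3,7-dien-1-yl]-3-methylideneoxolan-2-one | C=C1C(=O)O[C@@H](/C=C(\C)C[C@@H](O)C=C)[C@@H]1CC/C(C)=C/CCC(=C)CO | intermediate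
33 | (5E)-8-[(2S,3R)-2-[(1E,4R)-4-hydroxy-2-methylhexa-1,5-dien-1-yl]-4-methylidene-5-oxooxolan-3-yl]-6-methyl-2-methylideneoct-5-enal | C=C1C(=O)O[C@@H](/C=C(\C)C[C@@H](O)C=C)[C@@H]1CC/C(C)=C/CCC(=C)C=O | intermediate
34 | (5E)-8-[(2S,3R)-2-[(1E,4R)-4-hydroxy-2-methylhexa-1,5-dien-1-yl]-4-methylidene-5-oxooxolan-3-yl]-6-methyl-2-methylideneoct-5-enoic acid | C=C1C(=O)O[C@@H](/C=C(\C)C[C@@H](O)C=C)[C@@H]1CC/C(C)=C/CCC(=C)C(=O)O | intermediate
35 | mixed anhydride of 34 (at C19) and 2-methyl-6-nitrobenzoic acid | C=C1C(=O)O[C@@H](/C=C(\C)C[C@@H](O)C=C)[C@@H]1CC/C(C)=C/CCC(=C)C(=O)OC(=O)c1c(C)cccc1[N+](=O)[O-] | intermediate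
36 | (1R,10R,14S,4E,12E) macrolactone: 15-membered ring O–C19(=O)–C8(=CH2)–C7–C6–C5=C4(CH3)–C3–C2–C1–C14–C13=C12(CH3)–C11–C10(vinyl), trans-fused at C1–C14 to the α-methylene-γ-butyrolactone | C=C1C(=O)O[C@@H](/C=C(\C)C[C@@H](O2)C=C)[C@@H]1CC/C(C)=C/CCC(=C)C2=O | intermediate
37 | ovatodiolide, (1R,10R,14S,4E,12E)-cembra-4,8,12,15(17)-tetraene-19,10:16,14-diolide | C=C1C(=O)O[C@H]2/C=C(\C)C[C@@H]3C=C(CC/C=C(\C)CC[C@H]12)C(=O)O3 | intermediate
38 | 4-methylene-5β-hydroperoxyovatodiolide, (1R,5R,10R,14S,12E)-5-hydroperoxycembra-4(18),8,12,15(17)-tetraene-19,10:16,14-diolide | C=C1C(=O)O[C@H]2/C=C(\C)C[C@@H]3C=C(CC[C@@H](OO)C(=C)CC[C@H]12)C(=O)O3 | target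

## Step count and risks

Total steps: 22. Longest linear sequence: 16 steps (13 → 38; steps 7–22). The enal branch (1 → 12) is 6 steps.

The three steps most likely to fail:

**Step 15.** The vinylalane may lose geometry through its aluminium allenolate form, or C-alkylation by the iodomethylboronate may be sluggish. The fallback sets out from 27 and comes back at 29. Bu3SnH with Pd(PPh3)4 (THF, 0 °C) adds H and Sn syn across the ynoate, with tin on the α-carbon, to give the α-stannyl enoate F1. I2 (CH2Cl2, 0 °C) replaces tin with retention to give the α-iodo enoate F2. Negishi coupling of F2 with (pinacolboryl)methylzinc iodide F3 (from ICH2Bpin and Zn dust in THF) under Pd(PPh3)4 at rt forms the C15–C17 bond with retention and gives 29. The alkene geometry is then carried by configurationally stable vinyl–tin and vinyl–iodine bonds instead of a vinylalane.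

**Step 16.** The ester-deactivated boronate may add slowly to the β,β-disubstituted enal, or the catalyst may give poor facial control; this use of the phosphoric acid with an ester-bearing boronate is by analogy, not precedent (a wrong-face product is the separable (4S,5R) diastereomer of 31). The fallback sets out from 25 and 12 and comes back at 31, and replaces catalyst control by a stoichiometric auxiliary. Lithiation of 25 (n-BuLi, THF, −78 °C) and CO2 give the ynoic acid F4. DCC/DMAP esterification with the appropriate enantiomer of 8-phenylmenthol gives the 8-phenylmenthyl ynoate F5. Treatment with i-Bu2AlH/HMPA and then ICH2Bpin, as in step 15, gives the 8-phenylmenthyl allylboronate F6, in which the phenyl ring covers one face of the allyl unit. Sc(OTf)3-catalysed addition of F6 to 12 (CH2Cl2, −78 °C), followed by acid-promoted lactonisation that expels the auxiliary, gives 31. Whichever enantiomer of the auxiliary exposes the face leading to 31 is used.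

**Step 22.** Hydrogen abstraction from C6 would give the tertiary C4 hydroperoxide, and attack could occur on the wrong face. The fallback sets out from 37 and comes back at 38, and places the oxygen stepwise.
- mCPBA (CH2Cl2, NaHCO3, 0 °C) epoxidises the electron-rich C4=C5 bond to 4,5-epoxyovatodiolide F7.
- TMSOTf/2,6-lutidine (CH2Cl2, −78 → −20 °C) opens F7 at the tertiary carbon with loss of a C18 proton to give the allylic trimethylsilyl ether F8.
- Citric acid in MeOH converts F8 into the 4-methylene-5-ol F9.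
- Dess–Martin periodinane oxidises F9 to the enone F10, so the C5 configuration of F7–F9 does not matter.
- (R)-2-methyl-CBS-oxazaborolidine with catecholborane (PhMe, −78 °C) reduces the ketone to the (5S)-alcohol F11.
- MsCl/Et3N (CH2Cl2, −30 °C) gives the (5S)-mesylate F12.
- SN2 displacement with ethereal H2O2 (−20 → 0 °C) proceeds with inversion and gives the 5R hydroperoxide 38. Competing SN2′ attack at C18 is the main concern in this last displacement.

## Further compounds

F1 | step 15 | methyl (2E,6E)-10-{[(tert-butyldimethylsilyl)oxy]methyl}-6-methyl-2-(tributylstannyl)undeca-2,6,10-trienoate | COC(=O)/C([Sn](CCCC)(CCCC)CCCC)=C\CC/C(C)=C/CCC(=C)CO[Si](C)(C)C(C)(C)C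
F2 | step 15 | methyl (2E,6E)-10-{[(tert-butyldimethylsilyl)oxy]methyl}-2-iodo-6-methylundeca-2,6,10-trienoate | COC(=O)/C(I)=C\CC/C(C)=C/CCC(=C)CO[Si](C)(C)C(C)(C)C
F3 | step 15 | (pinacolboryl)methylzinc iodide | I[Zn]CB1OC(C)(C)C(C)(C)O1
F4 | step 16 | (6E)-10-{[(tert-butyldimethylsilyl)oxy]methyl}-6-methylundeca-6,10-dien-2-ynoic acid | OC(=O)C#CCC/C(C)=C/CCC(=C)CO[Si](C)(C)C(C)(C)C
F5 | step 16 | 8-phenylmenthyl (6E)-10-{[(tert-butyldimethylsilyl)oxy]methyl}-6-methylundeca-6,10-dien-2-ynoate (the structures of F5 and F6 do not show the hand of the auxiliary) | CC(C)(c1ccccc1)C1CCC(C)CC1OC(=O)C#CCC/C(C)=C/CCC(=C)CO[Si](C)(C)C(C)(C)C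
F6 | step 16 | 8-phenylmenthyl (2Z,6E)-10-{[(tert-butyldimethylsilyl)oxy]methyl}-6-methyl-2-[(4,4,5,5-tetramethyl-1,3,2-dioxaborolan-2-yl)methyl]undeca-2,6,10-trienoate | CC(C)(c1ccccc1)C1CCC(C)CC1OC(=O)/C(CB2OC(C)(C)C(C)(C)O2)=C\CC/C(C)=C/CCC(=C)CO[Si](C)(C)C(C)(C)C
F7 | step 22 | 4,5-epoxyovatodiolide (1R,10R,14S; trans-epoxide, C4/C5 face not assigned) | C=C1C(=O)O[C@H]2/C=C(\C)C[C@@H]3C=C(CCC4OC4(C)CC[C@H]12)C(=O)O3
F8 | step 22 | 4-methylene-5-(trimethylsilyloxy)ovatodiolide (1R,10R,14S; C5 not assigned) | C=C1C(=O)O[C@H]2/C=C(\C)C[C@@H]3C=C(CCC(O[Si](C)(C)C)C(=C)CC[C@H]12)C(=O)O3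
F9 | step 22 | 4-methylene-5-hydroxyovatodiolide (1R,10R,14S; C5 not assigned) | C=C1C(=O)O[C@H]2/C=C(\C)C[C@@H]3C=C(CCC(O)C(=C)CC[C@H]12)C(=O)O3
F10 | step 22 | 4-methylene-5-oxoovatodiolide (1R,10R,14S) | C=C1C(=O)O[C@H]2/C=C(\C)C[C@@H]3C=C(CCC(=O)C(=C)CC[C@H]12)C(=O)O3
F11 | step 22 | (1R,5S,10R,14S)-4-methylene-5-hydroxyovatodiolide | C=C1C(=O)O[C@H]2/C=C(\C)C[C@@H]3C=C(CC[C@H](O)C(=C)CC[C@H]12)C(=O)O3
F12 | step 22 | (1R,5S,10R,14S)-4-methylene-5-(methanesulfonyloxy)ovatodiolide | C=C1C(=O)O[C@H]2/C=C(\C)C[C@@H]3C=C(CC[C@H](OS(C)(=O)=O)C(=C)CC[C@H]12)C(=O)O3
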